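**Retrosynthetic overview**

- The target is the hydroxytyrosol ester of an all-trans 2-methyl-3-formyl-3,4-dihydro-2H-pyran-4-acetic acid with CO2Me on C5 (ring numbering O1, C2 to C6). The arene is bought; the dihydropyran is the only ring to be built.
- Enabling feature: C3 is the α-carbon of the formyl group and C4 is the β-carbon of the side-chain ester (OHC–C3–C4–CH2–CO2R, a 1,5-dicarbonyl Michael retron). O1 is the enol oxygen of the vinylogous carbonate O1–C6=C5–CO2Me and can tether donor and acceptor. The ring is therefore opened at C3–C4, to be closed by a 6-exo-trig enamine Michael addition of an acyclic aldehyde–dienoate.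
- The acyclic precursor, a (2E,4E)-4-(alkoxymethylidene)pent-2-enedioate, is cut at C4–C5 (Heck coupling of an α-iodo-β-alkoxyacrylate with the acrylate of silyl-protected hydroxytyrosol) and at O1–C6 (oxa-Michael addition of (S)-4,4-dimethoxybutan-2-ol to methyl propiolate).
- Stereochemistry: C2 comes from an enzymatic ketone reduction; C3 and C4 are set in the ring closure (matched amine catalyst, chair transition state, C3 under thermodynamic control). Desilylation ends the route.

Key step: step 7

Remark: the SMILES is read as the (2S,3R,4R)-isomer, with the methyl at C2, the formyl at C3 and the acetate arm at C4 mutually trans. This all-trans arrangement is assumed to be the thermodynamically preferred one at the epimerisable C3.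

**Route**

Step 1
Reactants: 1 hydroxytyrosol (2-(3,4-dihydroxyphenyl)ethanol); 2 vinyl acrylate
Product: 3 2-(3,4-dihydroxyphenyl)ethyl prop-2-enoate
Conditions: vinyl acrylate (3 equiv.), immobilised Candida antarctica lipase B, BHT (trace), MeCN/tert-butyl methyl ether, 40 °C
Reagents that add atoms: none
Why: Lipase-catalysed irreversible transesterification (acyl transfer from a vinyl ester, the released vinyl alcohol tautomerising to acetaldehyde) should acylate only the primary aliphatic hydroxyl, because phenolic hydroxyls are not accepted by the serine hydrolase; no stereocentre is formed.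

Step 2
Reactants: 3 2-(3,4-dihydroxyphenyl)ethyl prop-2-enoate
Product: 4 2-[3,4-bis(tert-butyldimethylsilyloxy)phenyl]ethyl prop-2-enoate
Conditions: TBSCl (2.4 equiv.), imidazole (5 equiv.), CH2Cl2, 0 °C to rt
Reagents that add atoms: tert-butyldimethylsilyl chloride, CC(C)(C)[Si](C)(C)Cl
Why: Standard imidazole-promoted silylation of phenols with a silyl chloride caps both catechol hydroxyls so that the arene survives the palladium and amine steps; no stereocentre is formed.

Step 3
Reactants: 5 4,4-dimethoxybutan-2-one
Product: 6 (2S)-4,4-dimethoxybutan-2-ol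
Conditions: alcohol dehydrogenase (chosen by screening to give the S alcohol), NAD+ (cat.), propan-2-ol (15% v/v), phosphate buffer pH 7.5, 30 °C
Reagents that add atoms: none
Why: Biocatalytic asymmetric ketone reduction with the selected enzyme delivers hydride from NADH to the Re face of the methyl ketone and so should set the S carbinol centre (later C2 of the ring), with propan-2-ol recycling the cofactor and the acetal inert at this pH.

Step 4
Reactants: 6 (2S)-4,4-dimethoxybutan-2-ol; 7 methyl propiolate
Product: 8 methyl (2E)-3-{[(2S)-4,4-dimethoxybutan-2-yl]oxy}prop-2-enoate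
Conditions: methyl propiolate (1.3 equiv.), N-methylmorpholine (1.0 equiv.), CH2Cl2, 0 °C to rt
Reagents that add atoms: none
Why: Amine-mediated oxa-Michael addition of an alcohol to an ynoate is the standard route to (E)-β-alkoxyacrylates; the C–O bond of the carbinol centre is not broken, so its configuration is retained, and the E alkene is the thermodynamic product.

Step 5
Reactants: 8 methyl (2E)-3-{[(2S)-4,4-dimethoxybutan-2-yl]oxy}prop-2-enoate
Product: 10 methyl (2Z)-3-{[(2S)-4,4-dimethoxybutan-2-yl]oxy}-2-iodoprop-2-enoate, via iodo-acetoxy adduct 9 (not isolated)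
Conditions: NIS (1.2 equiv.), AcOH (2 equiv.), CH2Cl2, rt; then Et3N (3 equiv.), 0 °C to rt
Reagents that add atoms: N-iodosuccinimide, O=C1CCC(=O)N1I
Why: Electrophilic α-iodination of a β-alkoxyacrylate by iodo-acetoxylation (iodonium attack at the enol-ether carbon, acetate capture at the oxocarbenium carbon) followed by base-induced E1cB loss of acetic acid is a sequence established for methyl 3-methoxyacrylate; ester and alkoxy group stay trans (the Z descriptor of the iodide) and the distant stereocentre is untouched.

Step 6
Reactants: 10 methyl (2Z)-3-{[(2S)-4,4-dimethoxybutan-2-yl]oxy}-2-iodoprop-2-enoate; 4 2-[3,4-bis(tert-butyldimethylsilyloxy)phenyl]ethyl prop-2-enoate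
Product: 11 1-{2-[3,4-bis(tert-butyldimethylsilyloxy)phenyl]ethyl} 5-methyl (2E,4E)-4-({[(2S)-4,4-dimethoxybutan-2-yl]oxy}methylidene)pent-2-enedioate
Conditions: Pd(OAc)2 (5 mol%), PPh3 (10 mol%), Ag2CO3 (1.1 equiv.), MeCN, 60 °C
Reagents that add atoms: none
Why: Mizoroki–Heck coupling of a vinyl iodide with an acrylate proceeds by oxidative addition with retention of the iodoalkene geometry, syn-insertion and syn-β-hydride elimination to give the (E)-enoate, while Ag2CO3 removes iodide and acts as a mild non-nucleophilic base that should spare the aryl silyl ethers and the acetal.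

Step 7
Reactants: 11 1-{2-[3,4-bis(tert-butyldimethylsilyloxy)phenyl]ethyl} 5-methyl (2E,4E)-4-({[(2S)-4,4-dimethoxybutan-2-yl]oxy}methylidene)pent-2-enedioate
Product: 13 methyl (2S,3R,4R)-4-(2-{2-[3,4-bis(tert-butyldimethylsilyloxy)phenyl]ethoxy}-2-oxoethyl)-3-formyl-2-methyl-3,4-dihydro-2H-pyran-5-carboxylate, via aldehyde 12 (not isolated)
Conditions: (a) Amberlyst-15, acetone/H2O (20:1), rt, then filtration and evaporation; (b) α,α-diphenylprolinol trimethylsilyl ether (20 mol%, enantiomer matched to the required 3R configuration), PhCO2H (20 mol%), toluene, 0 °C to rt, argon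
Reagents that add atoms: water, O
Why: Acid-catalysed acetal hydrolysis unveils the β-alkoxy aldehyde 12, which condenses with the secondary amine to an (E)-enamine whose α-carbon (C3) adds in a 6-exo-trig Michael fashion to C4, the β-carbon of the (E)-enoate held in reach by the vinylogous-carbonate tether O1–C6=C5; protonation of the ester enolate and hydrolysis of the iminium ion release 13 and the catalyst. The closest known reaction types are the amine-catalysed intramolecular Michael addition of formyl enoates and the ring-closing half of iminium–enamine oxa-Michael/Michael chromane syntheses. The dihydropyran is closed by C3–C4 bond formation through a chair-like transition state with the C2 methyl, the enamine carbon and the enoate arm all pseudo-equatorial, so C4 (R) should follow from the existing C2 (S) centre (2,4-cis), and C3 (R) from attack on the enamine face left open by the chosen catalyst enantiomer; this catalyst is matched with the substrate and would re-form 2S should retro-oxa-Michael and re-addition intervene. C3 stays epimerisable through the enamine or enol and is expected to settle in the all-trans arrangement. The step needs C-attack at C4 and not at C6 (which would give a four-membered ring), no amine exchange at the alkoxymethylidene carbon (bulky catalyst used as its benzoate salt) and an E enoate, which the Heck reaction delivers.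

Step 8
Reactants: 13 methyl (2S,3R,4R)-4-(2-{2-[3,4-bis(tert-butyldimethylsilyloxy)phenyl]ethoxy}-2-oxoethyl)-3-formyl-2-methyl-3,4-dihydro-2H-pyran-5-carboxylate
Product: 14 methyl (2S,3R,4R)-4-{2-[2-(3,4-dihydroxyphenyl)ethoxy]-2-oxoethyl}-3-formyl-2-methyl-3,4-dihydro-2H-pyran-5-carboxylate (target)
Conditions: Et3N·3HF (3 equiv.), THF, 0 °C to rt, argon
Reagents that add atoms: none
Why: Fluoride-driven cleavage of the two aryl silyl ethers (strong Si–F bond) with the mildly acidic amine–HF complex should avoid the enolate formation that would open the ring by β-elimination of O1; C3 already sits in its thermodynamic configuration, so no stereocentre is at risk.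

**Compound list**

1 | hydroxytyrosol, 2-(3,4-dihydroxyphenyl)ethanol | OCCc1ccc(O)c(O)c1 | starting material
2 | vinyl acrylate (ethenyl prop-2-enoate) | C=CC(=O)OC=C | starting material
3 | 2-(3,4-dihydroxyphenyl)ethyl prop-2-enoate | C=CC(=O)OCCc1ccc(O)c(O)c1 | intermediate
4 | 2-[3,4-bis(tert-butyldimethylsilyloxy)phenyl]ethyl prop-2-enoate | C=CC(=O)OCCc1ccc(O[Si](C)(C)C(C)(C)C)c(O[Si](C)(C)C(C)(C)C)c1 | intermediate
5 | 4,4-dimethoxybutan-2-one | CC(=O)CC(OC)OC | starting material
6 | (2S)-4,4-dimethoxybutan-2-ol | C[C@H](O)CC(OC)OC | intermediate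
7 | methyl propiolate (methyl prop-2-ynoate) | C#CC(=O)OC | starting material
8 | methyl (2E)-3-{[(2S)-4,4-dimethoxybutan-2-yl]oxy}prop-2-enoate | COC(=O)/C=C/O[C@@H](C)CC(OC)OC | intermediate
9 | methyl 3-acetoxy-3-{[(2S)-4,4-dimethoxybutan-2-yl]oxy}-2-iodopropanoate (diastereomer mixture, not isolated) | COC(=O)C(I)C(OC(C)=O)O[C@@H](C)CC(OC)OC | intermediate
10 | methyl (2Z)-3-{[(2S)-4,4-dimethoxybutan-2-yl]oxy}-2-iodoprop-2-enoate | COC(=O)/C(I)=C/O[C@@H](C)CC(OC)OC | intermediate
11 | 1-{2-[3,4-bis(tert-butyldimethylsilyloxy)phenyl]ethyl} 5-methyl (2E,4E)-4-({[(2S)-4,4-dimethoxybutan-2-yl]oxy}methylidene)pent-2-enedioate | COC(=O)/C(/C=C/C(=O)OCCc1ccc(O[Si](C)(C)C(C)(C)C)c(O[Si](C)(C)C(C)(C)C)c1)=C/O[C@@H](C)CC(OC)OC | intermediate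
12 | 1-{2-[3,4-bis(tert-butyldimethylsilyloxy)phenyl]ethyl} 5-methyl (2E,4E)-4-({[(2S)-4-oxobutan-2-yl]oxy}methylidene)pent-2-enedioate (not isolated) | COC(=O)/C(/C=C/C(=O)OCCc1ccc(O[Si](C)(C)C(C)(C)C)c(O[Si](C)(C)C(C)(C)C)c1)=C/O[C@@H](C)CC=O | intermediate
13 | methyl (2S,3R,4R)-4-(2-{2-[3,4-bis(tert-butyldimethylsilyloxy)phenyl]ethoxy}-2-oxoethyl)-3-formyl-2-methyl-3,4-dihydro-2H-pyran-5-carboxylate | COC(=O)C1=CO[C@@H](C)[C@H](C=O)[C@H]1CC(=O)OCCc1ccc(O[Si](C)(C)C(C)(C)C)c(O[Si](C)(C)C(C)(C)C)c1 | intermediate
14 | methyl (2S,3R,4R)-4-{2-[2-(3,4-dihydroxyphenyl)ethoxy]-2-oxoethyl}-3-formyl-2-methyl-3,4-dihydro-2H-pyran-5-carboxylate | COC(=O)C1=CO[C@@H](C)[C@H](C=O)[C@H]1CC(=O)OCCc1ccc(O)c(O)c1 | target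

**Step count and risks**

Total steps: 8. Longest linear sequence: 6 (steps 3, 4, 5, 6, 7, 8).

Steps most likely to fail, with one fallback each:

Step 7 (key step). What may go wrong: retro-oxa-Michael β-elimination of the enol leaving group from the enamine or iminium ion (loss of the C2 unit as crotonaldehyde), consumption of the amine by addition–elimination at C6, or insufficient facial selectivity at C4. The fallback replaces the polar closure by a radical one, which cannot expel O1; it sets out from 11 and comes back to the route at 13. Treatment of 11 with TMSOTf and iPr2NEt (CH2Cl2, −20 °C) would convert the dimethyl acetal into the methyl enol ether, 1-{2-[3,4-bis(tert-butyldimethylsilyloxy)phenyl]ethyl} 5-methyl (2E,4E)-4-({[(2S)-4-methoxybut-3-en-2-yl]oxy}methylidene)pent-2-enedioate F1. NBS in MeOH/CH2Cl2 at −40 °C would then give the α-bromo dimethyl acetal, 1-{2-[3,4-bis(tert-butyldimethylsilyloxy)phenyl]ethyl} 5-methyl (2E,4E)-4-({[(2S)-3-bromo-4,4-dimethoxybutan-2-yl]oxy}methylidene)pent-2-enedioate F2. Slow addition of Bu3SnH with AIBN (benzene, 80 °C) would generate the C3 radical, which closes the same C3–C4 bond by 6-exo-trig Giese addition to the enoate through a chair transition state with the C2 methyl equatorial (2,4-cis). This would give methyl (2S,4R)-4-(2-{2-[3,4-bis(tert-butyldimethylsilyloxy)phenyl]ethoxy}-2-oxoethyl)-3-(dimethoxymethyl)-2-methyl-3,4-dihydro-2H-pyran-5-carboxylate F3 as C3 epimers. Acetal hydrolysis (Amberlyst-15, wet acetone) and equilibration of C3 with the benzoate salt of the step 7 amine should then lead to 13.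

Step 5. What may go wrong: capture of the iodonium or oxocarbenium intermediate by an acetal oxygen, acetal loss in acetic acid, or incomplete elimination to the vinyl iodide. The fallback replaces halogenation and cross-coupling by a C–H functionalisation; it sets out from 8 (together with 4) and comes back to the route at 11. A dehydrogenative Heck reaction of the Fujiwara–Moritani type would be used: Pd(OAc)2 (10 mol%), AgOAc (2 equiv.), pivalic acid, MeCN, 60 °C. Electrophilic palladation of the nucleophilic α-carbon of the β-alkoxyacrylate by divalent palladium, insertion of 4 and β-hydride elimination should give 11 directly. No new compound arises on this way (F0), and step 6 is no longer needed.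

Step 8. What may go wrong: ring opening by β-elimination of O1 from the aldehyde enolate under fluoride, epimerisation, or air oxidation of the liberated catechol during work-up. The fallback removes the silyl groups before the ring is closed, so that the sensitive β-alkoxy aldehyde never meets fluoride and the ring closure becomes the last operation; it sets out from 11 and comes back to the route at 14. Et3N·3HF in THF would give the free catechol, 1-[2-(3,4-dihydroxyphenyl)ethyl] 5-methyl (2E,4E)-4-({[(2S)-4,4-dimethoxybutan-2-yl]oxy}methylidene)pent-2-enedioate F4. Under the conditions of step 7 (argon) this would be hydrolysed to the aldehyde, 1-[2-(3,4-dihydroxyphenyl)ethyl] 5-methyl (2E,4E)-4-({[(2S)-4-oxobutan-2-yl]oxy}methylidene)pent-2-enedioate F5 (not isolated), which should cyclise to 14, the catechol acting at most as a weak acid co-catalyst.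

**Further compounds**

F1 | step 7 | 1-{2-[3,4-bis(tert-butyldimethylsilyloxy)phenyl]ethyl} 5-methyl (2E,4E)-4-({[(2S)-4-methoxybut-3-en-2-yl]oxy}methylidene)pent-2-enedioate (enol ether as E/Z mixture) | COC(=O)/C(/C=C/C(=O)OCCc1ccc(O[Si](C)(C)C(C)(C)C)c(O[Si](C)(C)C(C)(C)C)c1)=C/O[C@@H](C)C=COC
F2 | step 7 | 1-{2-[3,4-bis(tert-butyldimethylsilyloxy)phenyl]ethyl} 5-methyl (2E,4E)-4-({[(2S)-3-bromo-4,4-dimethoxybutan-2-yl]oxy}methylidene)pent-2-enedioate (epimers at the bromide carbon) | COC(=O)/C(/C=C/C(=O)OCCc1ccc(O[Si](C)(C)C(C)(C)C)c(O[Si](C)(C)C(C)(C)C)c1)=C/O[C@@H](C)C(Br)C(OC)OC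
F3 | step 7 | methyl (2S,4R)-4-(2-{2-[3,4-bis(tert-butyldimethylsilyloxy)phenyl]ethoxy}-2-oxoethyl)-3-(dimethoxymethyl)-2-methyl-3,4-dihydro-2H-pyran-5-carboxylate (epimers at C3) | COC(=O)C1=CO[C@@H](C)C(C(OC)OC)[C@H]1CC(=O)OCCc1ccc(O[Si](C)(C)C(C)(C)C)c(O[Si](C)(C)C(C)(C)C)c1
F0 | step 5 | none | none
F4 | step 8 | 1-[2-(3,4-dihydroxyphenyl)ethyl] 5-methyl (2E,4E)-4-({[(2S)-4,4-dimethoxybutan-2-yl]oxy}methylidene)pent-2-enedioate | COC(=O)/C(/C=C/C(=O)OCCc1ccc(O)c(O)c1)=C/O[C@@H](C)CC(OC)OC
F5 | step 8 | 1-[2-(3,4-dihydroxyphenyl)ethyl] 5-methyl (2E,4E)-4-({[(2S)-4-oxobutan-2-yl]oxy}methylidene)pent-2-enedioate (not isolated) | COC(=O)/C(/C=C/C(=O)OCCc1ccc(O)c(O)c1)=C/O[C@@H](C)CC=O
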